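**Retrosynthetic overview**
1. Target 17 comes from methyl ester 16 by removal of three benzyl groups; 16 comes from keto acid 14, and 14 from hydroxide opening of the (Z)-butylidenephthalide 15.
2. Key disconnection: the C6'–C(acyl) bond and the lactone C–O bond of 15, formed together by carboxylate-directed C6'–H acylation of the 2-aryloxy-4-methoxybenzoic acid 12 with pentanoic anhydride 13. The feature used is that ring B holds the ester carbon on C1' and the pentanoyl carbon on the neighbouring C6', while C2' is blocked by the diaryl ether oxygen.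
3. 12 comes from Ullmann C2'–O coupling of the ring A phenol 10 with 2-bromo-4-methoxybenzoic acid 11.
4. 10 comes from olivetol 1 by O-benzylation, Vilsmeier formylation, Pinnick oxidation, benzyl ester formation, bromination at position 5 of ring A and borylation–oxidation.
5. Ring order: both benzene rings are bought; the only ring made is the five-membered lactone of 15 (step 8), which is opened again in step 9.

Key step: step 8

Remark on numbering: ring A is numbered as in olivetolic acid (position 1 carboxyl carbon, positions 2 and 4 oxygen-bearing, position 3 hydrogen, position 5 diaryl ether carbon, position 6 pentyl carbon), and the names of 5 to 10 follow this numbering. Ring B is primed (C1' carboxyl carbon, C2' aryloxy, C4' methoxy, C6' pentanoyl). "ArO" stands for the ring A aryloxy residue of phenol 10, that is ring A joined through the oxygen on position 5, with benzyl groups on the oxygens of positions 2 and 4 and on the carboxyl of position 1. The target has no stereocentre; the only stereo element on the route is the Z alkene of 15, which is erased in step 9.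

**Step 1**
Reactants: 1 olivetol (5-pentylresorcinol); 2 benzyl bromide (two equivalents)
Product: 3 1,3-bis(benzyloxy)-5-pentylbenzene
Conditions: BnBr (2.2 equiv), K2CO3, DMF, 60 °C
Reagents that add atoms: benzyl bromide, BrCc1ccccc1 (the second equivalent; the two benzyl groups of 3 come from two molecules of 2)
Why: Williamson ether synthesis on two unhindered phenols, for which K2CO3 in DMF should give clean double O-alkylation.

**Step 2**
Reactants: 3 1,3-bis(benzyloxy)-5-pentylbenzene
Product: 5 2,4-bis(benzyloxy)-6-pentylbenzaldehyde, via aryliminium chloride 4 (not isolated)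
Conditions: POCl3, DMF, 0 to 70 °C; then H2O
Reagents that add atoms: N,N-dimethylformamide, CN(C)C=O; phosphoryl chloride, O=P(Cl)(Cl)Cl (chloride counter-ion of 4 only); water, O
Why: Vilsmeier–Haack formylation, in which the chloroiminium ion should attack the position para to one benzyloxy group and ortho to the other, the site between the two ethers being the more crowded one, as is usual for 3,5-dialkoxyalkylbenzenes.

**Step 3**
Reactants: 5 2,4-bis(benzyloxy)-6-pentylbenzaldehyde
Product: 6 2,4-bis(benzyloxy)-6-pentylbenzoic acid
Conditions: NaClO2, NaH2PO4, 2-methyl-2-butene, t-BuOH/THF/H2O, rt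
Reagents that add atoms: sodium chlorite, [Na+].[O-]Cl=O
Why: Pinnick oxidation, in which chlorous acid oxidises the aldehyde while 2-methyl-2-butene traps the hypochlorous acid that would otherwise chlorinate the electron-rich ring.

**Step 4**
Reactants: 6 2,4-bis(benzyloxy)-6-pentylbenzoic acid; 2 benzyl bromide
Product: 7 benzyl 2,4-bis(benzyloxy)-6-pentylbenzoate
Conditions: BnBr, K2CO3, DMF, rt
Reagents that add atoms: none
Why: Carboxylate O-alkylation (SN2 at the benzylic carbon), which is not slowed by the two ortho substituents because the bond is formed away from the crowded carbonyl carbon.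

**Step 5**
Reactants: 7 benzyl 2,4-bis(benzyloxy)-6-pentylbenzoate
Product: 8 benzyl 2,4-bis(benzyloxy)-5-bromo-6-pentylbenzoate
Conditions: NBS, MeCN, 0 °C to rt, dark
Reagents that add atoms: N-bromosuccinimide, O=C1CCC(=O)N1Br
Why: Electrophilic aromatic bromination, expected at position 5 of ring A because it is para to the ether on position 2 and ortho to the ether on position 4, while position 3 is wedged between two benzyloxy groups; polar solvent and exclusion of light should suppress radical benzylic bromination.

**Step 6**
Reactants: 8 benzyl 2,4-bis(benzyloxy)-5-bromo-6-pentylbenzoate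
Product: 10 benzyl 2,4-bis(benzyloxy)-5-hydroxy-6-pentylbenzoate, via pinacol boronate 9 (not isolated)
Conditions: B2pin2, Pd(OAc)2/SPhos (cat.), KOAc, dioxane, 90 °C; then 30% H2O2, aq. NaOH, THF, 0 °C
Reagents that add atoms: bis(pinacolato)diboron, CC1(C)OB(OC1(C)C)B1OC(C)(C)C(C)(C)O1 (boron and pinacol of intermediate 9 only); hydrogen peroxide, OO
Why: Miyaura borylation (zerovalent palladium inserts into the C–Br bond, and the bulky biarylphosphine is chosen for the di-ortho-substituted centre) followed by alkaline peroxide oxidation of the C–B bond with aryl migration from boron to oxygen; the benzoate ester flanked by pentyl and benzyloxy groups should resist hydroperoxide at 0 °C.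

**Step 7**
Reactants: 10 benzyl 2,4-bis(benzyloxy)-5-hydroxy-6-pentylbenzoate; 11 2-bromo-4-methoxybenzoic acid
Product: 12 2-(ArO)-4-methoxybenzoic acid
Conditions: CuI (cat.), N,N-dimethylglycine (cat.), Cs2CO3, DMF, 100 °C; then 1 M HCl
Reagents that add atoms: none
Why: Ullmann diaryl ether condensation, in which the ortho carboxylate of 11 accelerates copper insertion into the C–Br bond, so that even the phenoxide flanked by pentyl and benzyloxy groups should couple; the anhydrous carbonate leaves the benzyl ester intact.

**Step 8**
Reactants: 12 2-(ArO)-4-methoxybenzoic acid; 13 pentanoic anhydride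
Product: 15 (Z)-3-butylidene-5-methoxy-7-(ArO)isobenzofuran-1(3H)-one, via keto acid 14 (not isolated)
Conditions: [Rh(cod)Cl]2 (cat.), CsF, NMP, 150 °C
Reagents that add atoms: none
Why: The caesium carboxylate of 12 binds monovalent rhodium and delivers it into the C6'–H bond to give a five-membered rhodacycle; pentanoic anhydride then adds oxidatively through an acyl–oxygen bond to give an acyl(aryl) complex of trivalent rhodium, and reductive elimination forms the C6'–C(=O) bond of keto acid 14. The reaction type is the known rhodium-catalysed ortho C–H acylation of benzoic acids with aliphatic anhydrides, which delivers 3-alkylidenephthalides directly. The lactone closes 5-exo-trig by attack of the carboxyl oxygen on the ketone carbonyl, and loss of water from the hydroxyphthalide, helped by the excess anhydride, gives the enol lactone. No stereocentre is formed; the Z alkene, with the propyl chain turned away from the peri C–H, is the thermodynamic isomer and is erased in step 9. The selectivity needed is ortho site selectivity, and it is secured because C6'–H is the only hydrogen ortho to a free carboxyl: C2' carries the aryloxy group, and the ring A carboxyl is a benzyl ester with both ortho positions substituted. Xanthone formation by acylation of ring A is excluded because positions 4 and 6 of ring A, the two positions ortho to the ether oxygen, are substituted, and no free hydroxyl is present to be acylated.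

**Step 9**
Reactants: 15 (Z)-3-butylidene-5-methoxy-7-(ArO)isobenzofuran-1(3H)-one
Product: 14 2-(ArO)-4-methoxy-6-pentanoylbenzoic acid
Conditions: KOH, THF/H2O, rt; then 1 M HCl
Reagents that add atoms: potassium hydroxide, [K+].[OH-]
Why: Saponification of the enol lactone (hydroxide adds to the lactone carbonyl and the enolate leaves, tautomerising to the butyl ketone) should give the same keto acid that passes through step 8 unseen; the use of hydroxide with no alcohol present avoids the alkoxide-induced rearrangement of alkylidenephthalides to indane-1,3-diones, and the doubly ortho-substituted ring A benzyl ester should survive at room temperature.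

**Step 10**
Reactants: 14 2-(ArO)-4-methoxy-6-pentanoylbenzoic acid
Product: 16 methyl 2-(ArO)-4-methoxy-6-pentanoylbenzoate
Conditions: MeI, KHCO3, DMF, rt
Reagents that add atoms: iodomethane, CI
Why: SN2 O-methylation of the carboxylate, which should give the open-chain keto ester and not the cyclic pseudo ester because the anion reacts through its carboxylate oxygen; the weak base should not enolise the ketone.

**Step 11**
Reactants: 16 methyl 2-(ArO)-4-methoxy-6-pentanoylbenzoate
Product: 17 4,6-dihydroxy-3-[5-methoxy-2-(methoxycarbonyl)-3-pentanoylphenoxy]-2-pentylbenzoic acid (CNP0262789.0)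
Conditions: H2 (1 atm), 10% Pd/C, EtOAc, rt
Reagents that add atoms: none
Why: Catalytic hydrogenolysis of two benzyl ethers and one benzyl ester, which should be faster than reduction of the aryl ketone crowded by its ortho ester if the reaction is stopped after three equivalents of hydrogen; the neutral conditions at room temperature should not decarboxylate the resorcylic acid.

**Compound list**
1 | olivetol (5-pentylbenzene-1,3-diol) | CCCCCc1cc(O)cc(O)c1 | starting material
2 | benzyl bromide | BrCc1ccccc1 | starting material
3 | 1,3-bis(benzyloxy)-5-pentylbenzene | CCCCCc1cc(OCc2ccccc2)cc(OCc2ccccc2)c1 | intermediate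
4 | N-[2,4-bis(benzyloxy)-6-pentylbenzylidene]-N-methylmethanaminium chloride (aryliminium chloride) | CCCCCc1cc(OCc2ccccc2)cc(OCc2ccccc2)c1C=[N+](C)C.[Cl-] | intermediate
5 | 2,4-bis(benzyloxy)-6-pentylbenzaldehyde | CCCCCc1cc(OCc2ccccc2)cc(OCc2ccccc2)c1C=O | intermediate
6 | 2,4-bis(benzyloxy)-6-pentylbenzoic acid | CCCCCc1cc(OCc2ccccc2)cc(OCc2ccccc2)c1C(=O)O | intermediate
7 | benzyl 2,4-bis(benzyloxy)-6-pentylbenzoate | CCCCCc1cc(OCc2ccccc2)cc(OCc2ccccc2)c1C(=O)OCc1ccccc1 | intermediate
8 | benzyl 2,4-bis(benzyloxy)-5-bromo-6-pentylbenzoate (bromine on position 5 of ring A, between the pentyl-bearing carbon and the ether carbon of position 4) | CCCCCc1c(Br)c(OCc2ccccc2)cc(OCc2ccccc2)c1C(=O)OCc1ccccc1 | intermediate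
9 | benzyl 2,4-bis(benzyloxy)-6-pentyl-5-(4,4,5,5-tetramethyl-1,3,2-dioxaborolan-2-yl)benzoate | CCCCCc1c(B2OC(C)(C)C(C)(C)O2)c(OCc2ccccc2)cc(OCc2ccccc2)c1C(=O)OCc1ccccc1 | intermediate
10 | benzyl 2,4-bis(benzyloxy)-5-hydroxy-6-pentylbenzoate (ring A phenol) | CCCCCc1c(O)c(OCc2ccccc2)cc(OCc2ccccc2)c1C(=O)OCc1ccccc1 | intermediate
11 | 2-bromo-4-methoxybenzoic acid | COc1ccc(C(=O)O)c(Br)c1 | starting material
12 | 2-[4,6-bis(benzyloxy)-3-(benzyloxycarbonyl)-2-pentylphenoxy]-4-methoxybenzoic acid | CCCCCc1c(Oc2cc(OC)ccc2C(=O)O)c(OCc2ccccc2)cc(OCc2ccccc2)c1C(=O)OCc1ccccc1 | intermediate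
13 | pentanoic anhydride | CCCCC(=O)OC(=O)CCCC | starting material
14 | 2-[4,6-bis(benzyloxy)-3-(benzyloxycarbonyl)-2-pentylphenoxy]-4-methoxy-6-pentanoylbenzoic acid | CCCCCc1c(Oc2cc(OC)cc(C(=O)CCCC)c2C(=O)O)c(OCc2ccccc2)cc(OCc2ccccc2)c1C(=O)OCc1ccccc1 | intermediate
15 | (Z)-7-[4,6-bis(benzyloxy)-3-(benzyloxycarbonyl)-2-pentylphenoxy]-3-butylidene-5-methoxyisobenzofuran-1(3H)-one | CCC/C=C1\OC(=O)c2c(Oc3c(CCCCC)c(C(=O)OCc4ccccc4)c(OCc4ccccc4)cc3OCc3ccccc3)cc(OC)cc21 | intermediate
16 | methyl 2-[4,6-bis(benzyloxy)-3-(benzyloxycarbonyl)-2-pentylphenoxy]-4-methoxy-6-pentanoylbenzoate | CCCCCc1c(Oc2cc(OC)cc(C(=O)CCCC)c2C(=O)OC)c(OCc2ccccc2)cc(OCc2ccccc2)c1C(=O)OCc1ccccc1 | intermediate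
17 | 4,6-dihydroxy-3-[5-methoxy-2-(methoxycarbonyl)-3-pentanoylphenoxy]-2-pentylbenzoic acid | CCCCCc1c(Oc2cc(OC)cc(C(=O)CCCC)c2C(=O)OC)c(O)cc(O)c1C(=O)O | target

**Step count**
Total steps: 11. Longest linear sequence: 11 steps (olivetol 1 to target 17).

**Steps most likely to fail**

Step 8. The crowded carboxylate may not bring rhodium into the C6'–H bond at a useful rate, so that protodecarboxylation of the ortho-substituted acid or benzyl transfer from the ring A ester at 150 °C outruns the acylation. The fallback sets out from phenol 10 and returns at phthalide 15, and installs a halogen handle in place of the C–H bond. Commercial 1,3-dibromo-5-methoxybenzene would be lithiated between the two bromine atoms with LiN(iPr)2 (THF, −78 °C) and quenched with CO2 to give 2,6-dibromo-4-methoxybenzoic acid F1. Ullmann coupling of 10 with an excess of F1 under the step 7 conditions, stopped at single substitution, should give the 6'-bromo acid 2-(ArO)-6-bromo-4-methoxybenzoic acid F2. Sonogashira coupling of F2 with pent-1-yne (Pd(PPh3)2Cl2, CuI, Et3N, DMF, 80 °C) should give the alkynyl acid 2-(ArO)-4-methoxy-6-(pent-1-ynyl)benzoic acid F3. Under the same copper conditions the carboxylate of F3 should add 5-exo-dig across the alkyne, the established route from 2-halobenzoic acids and terminal alkynes to (Z)-3-alkylidenephthalides, to give 15.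

Step 7. C–O bond formation at copper may be slow for a phenoxide flanked by pentyl and benzyloxy groups, so that reductive loss of bromine from 11 consumes the aryl halide. The fallback sets out from phenol 10 and returns at acid 12. Nucleophilic aromatic substitution of the phenoxide of 10 on commercial 2-fluoro-4-methoxybenzaldehyde (Cs2CO3, DMSO, 110 °C), where the ortho formyl group activates the fluoride, should give the diaryl ether aldehyde 2-(ArO)-4-methoxybenzaldehyde F4. Pinnick oxidation of F4 (NaClO2, NaH2PO4, 2-methyl-2-butene) should then give 12.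

Step 6. Transmetallation at the aryl–palladium centre flanked by pentyl and benzyloxy groups may be slow, so that protodebromination back to 7 dominates. The fallback sets out from ester 7, leaves out step 5, and returns at phenol 10. Formylation of 7 at position 5 of ring A with Cl2CHOMe and AgOTf (CH2Cl2, −78 °C) should give benzyl 2,4-bis(benzyloxy)-5-formyl-6-pentylbenzoate F5. Baeyer–Villiger oxidation of F5 with mCPBA (CH2Cl2, rt), in which the electron-rich aryl group migrates, should give the aryl formate benzyl 2,4-bis(benzyloxy)-5-(formyloxy)-6-pentylbenzoate F6. Methanolysis of F6 (K2CO3, MeOH, 0 °C) should give 10.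

**Further compounds**
F1 | step 8 | 2,6-dibromo-4-methoxybenzoic acid | COc1cc(Br)c(C(=O)O)c(Br)c1
F2 | step 8 | 2-[4,6-bis(benzyloxy)-3-(benzyloxycarbonyl)-2-pentylphenoxy]-6-bromo-4-methoxybenzoic acid | CCCCCc1c(Oc2cc(OC)cc(Br)c2C(=O)O)c(OCc2ccccc2)cc(OCc2ccccc2)c1C(=O)OCc1ccccc1
F3 | step 8 | 2-[4,6-bis(benzyloxy)-3-(benzyloxycarbonyl)-2-pentylphenoxy]-4-methoxy-6-(pent-1-yn-1-yl)benzoic acid | CCCC#Cc1cc(OC)cc(Oc2c(CCCCC)c(C(=O)OCc3ccccc3)c(OCc3ccccc3)cc2OCc2ccccc2)c1C(=O)O
F4 | step 7 | benzyl 4,6-bis(benzyloxy)-3-(2-formyl-5-methoxyphenoxy)-2-pentylbenzoate | CCCCCc1c(Oc2cc(OC)ccc2C=O)c(OCc2ccccc2)cc(OCc2ccccc2)c1C(=O)OCc1ccccc1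
F5 | step 6 | benzyl 2,4-bis(benzyloxy)-5-formyl-6-pentylbenzoate | CCCCCc1c(C=O)c(OCc2ccccc2)cc(OCc2ccccc2)c1C(=O)OCc1ccccc1
F6 | step 6 | benzyl 2,4-bis(benzyloxy)-5-(formyloxy)-6-pentylbenzoate | CCCCCc1c(OC=O)c(OCc2ccccc2)cc(OCc2ccccc2)c1C(=O)OCc1ccccc1
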